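## Analysis of the target

Target **37** is a longipinane. A cyclobutane (C4–C5–C11–C10) is bridged across one diagonal (C4/C11) by C3–C2–C1, which gives the six-membered rings, and across the other (C5/C10) by C6–C7–C8–C9, which gives the seven-membered ring. C1 is the ketone, C3 carries a methyl group, C6 the gem-dimethyl group, C7 and C9 the ester oxygens, and C10 is the quaternary methyl-bearing carbon. There are seven stereocentres, (3R,4S,5S,7R,9R,10R,11R). C4, C5, C10 and C11 are tied together by the ring system, so the independent elements are C7, C9 (the two oxygens are trans across the seven-membered ring) and C3, whose methyl group points to the C5 side, away from the C10 methyl. The sensitive groups are the two angelates on neopentylic carbinols (they drift from Z to E under nucleophilic or basic acylation), the ketone next to the four-membered ring, and the C9 oxygen, which is cyclobutylcarbinylic and would trigger ring expansion if ionised. The difficulty is the strained ring carrying a quaternary carbon flanked by two oxygenated, hindered positions, together with control of C3. The strategy rests on one feature: C10 is bonded both to the oxygenated C9 and to C4, and C4 becomes the β-carbon of an unsaturated ester once C3 carries a carboxyl group. A C9–C10 epoxide in a cis-fused bicycle (seven-membered ring A: C5–C6–C7–C8–C9–C10–C11; six-membered ring B: C11–C1–C2–C3=C4–C5) is therefore a latent tertiary C10 radical held next to its acceptor, and it delivers the C9 oxygen in the same step. Longipinane locants are used from compound **18** onwards.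

## Retrosynthetic reasoning

**Ester C–O bonds at C7 and C9 (37 ⇒ 33 + two molecules of 34).** The angelates are cut first because they would not survive hydride reagents, strong base or the radical step. The forward reaction has to acylate the two hindered secondary alcohols of **33** one after the other in the same flask. Each acylation consumes one molecule of **34** activated as **35**, the monoester **36** is passed through, and Z-to-E isomerisation must be avoided.

**C3 methyl and protecting groups (33 ⇒ 32 ⇒ 29).** The C3 methyl is traced back to a methoxycarbonyl group, because only an acceptor-substituted C3=C4 bond takes a carbon radical at C4. The C1 ketone is kept as a ketal and the C7 alcohol as a silyl ether until the end. Forward, the ester of **29** is reduced through **30** and **31** to the methyl group of **32**, and one acidic step releases **33**.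

**C4–C10 bond (29 ⇒ 28 ⇒ 27).** This is the cyclobutane bond that ends on the quaternary carbon. Cutting it removes the ring strain and leaves an unstrained cis-fused bicycle, whereas cutting C4–C5, C5–C11 or C10–C11 would leave bridged medium rings. The C9 oxygen becomes the radical trigger as the epoxide of **27**. The forward step must open the epoxide at C10, close the ring 4-exo onto C4 and reduce the resulting C3 radical; **28** is then equilibrated at C3 to **29**.

**Epoxide and C3=C4 (27 ⇒ 26 ⇒ 25).** The epoxide comes from the electron-rich C9=C10 alkene of **26**, attacked on the face of the ring-fusion hydrogens. C3=C4 is the only double bond of ring B and is cut by ring-closing metathesis to the vinyl group and the acrylate of **25**.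

**C1–C2 bond (25 ⇒ 24 ⇒ 23 ⇒ 21 + 22).** The acrylate unit C2–C3 is added as the allyl metal derived from **22** to the C1 aldehyde of **21**. Oxidation to **24** and ketalisation to **25** follow at once, so that neither double-bond migration nor the later reductant can touch C1.

**Oxidation levels at C4 and C1 (21 ⇒ 20 ⇒ 19 ⇒ 18).** The vinyl group on C5 is made from the ester of **18** only after ring A is closed; a C4 vinyl group present earlier would close a six-membered ring with C9 instead. The C1 aldehyde is stored as the dimethyl acetal.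

**C9=C10 bond (18 ⇒ 17).** Ring A is cut at its only double bond. Metathesis between the allyl group on C7 and the butenyl group on C11 of **17** has no competing partner at this stage.

**C5–C11 bond (17 ⇒ 13 ⇒ 8 + 12).** The two adjacent methine carbons must carry their exocyclic carbons cis on ring A, which additions to a preformed ring would not give. A [3,3] shift of ester **13** through a chair makes both centres at once. Their relative configuration follows from the alkene and ketene acetal geometries, and their absolute configuration from the carbinol centre of **12**. The ester bond joins the two halves.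

**Fragments (8 ⇒ 5 ⇒ 3 ⇒ 1; 12 ⇒ 11 ⇒ 9 + 10).** C7–C8 is cut to aldehyde **3** and an allyl nucleophile; this reagent-controlled allylation sets C7. Alcohol **12** comes from enone **11** by catalytic asymmetric reduction, and **11** from **9** and **10** by olefination.

## Alternatives that were turned down

**Alternative 1:** The whole skeleton is disconnected to farnesyl diphosphate A1. Forward, a sesquiterpene cyclase ionises A1 and forms C5–C6, C5–C11 and C4–C10 in one active site to give α-longipinene A2. In its favour, no chemical route can match a single step that forms three skeletal bonds, all three rings and the four ring stereocentres, and on that point it is stronger than the chosen route. Against it, A2 is a hydrocarbon. The C1 ketone could be reached by allylic oxidation, but C7 and C9 are unactivated methylene groups flanking C8. Two site- and face-selective C–H oxidations giving the trans diol would need tailored oxidation enzymes or directing groups that the molecule does not offer, and a cyclase of the right enantiomeric preference and product fidelity has to be available. The chosen route is longer on the skeleton, but it carries the C7 oxygen from the first stereocentre and draws the C9 oxygen from the epoxide that closes the ring, so no late C–H oxidation is needed.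

**Alternative 2:** Ring B is disconnected at C3–C4 and C1–C11 to the prochiral cyclobutanone A3 and crotonaldehyde A4. Forward, a chiral secondary amine makes A3 add through C4 to the β-carbon of A4 and then through C11 to the aldehyde carbon, giving the bicyclic ketol A5. In its favour, the four-membered ring is bought and not made, C3 arrives as a methyl group with its configuration, and C10 is desymmetrised catalytically. On the C3 problem it is stronger than the chosen route, which spends four steps on it. Against it, the second bond must form from the other α-carbon of a cyclobutanone to give a bridged aldol, through a strained enamine and against retro-aldol. After A5 the whole seven-membered ring is still missing: the C5 carbonyl must be converted into a methine attached to the quaternary C6, and a ring carrying both oxygens must be closed across the cyclobutane diagonal from a one-carbon arm. The chosen route reverses the order: the medium ring is made early by dependable metathesis and then serves to hold the partners of the small-ring closure together.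

**Alternative 3:** The C7–C8 and C8–C9 bonds are disconnected by removing C8, which leads to the lower homologue A6 with a six-membered ring C and a C9 ketone. Forward, a silyl diazomethane under aluminium Lewis-acid activation adds to the C9 ketone of A6, the C7 methylene migrates, and longipinan-9-one A7 results. In its favour, the reaction class is dependable, the less substituted carbon migrates so the carbonyl stays on C9, and C9 ends at a useful oxidation level in one step; on that single point it is as good as the epoxide. Against it, A6 contains the same cyclobutane and quaternary carbon, so the central problem is only moved to an unsolved precursor. After the expansion C7 has no oxygen and is β to the ketone, so it would need desaturation and a conjugate oxygen addition at a neopentylic carbon with trans control. The chosen route sets the C7 oxygen by reagent control at the start and builds C9–O into the ring-closing event.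

Key step: step 17

Remark on the chemistry (assumption): the titanium enolate formed in step 17 is taken to be protonated from the less hindered C5 side, so the ester first stands on the side of the C10 methyl group (3S), and step 18 is kept as a separate equilibration to the 3R ester.

Remark on the chemistry (assumption): in step 23 the C9 hydroxyl, next to the tied-back cyclobutane carbon, is taken to be acylated before the C7 hydroxyl next to the gem-dimethyl carbon; the order has no bearing on the outcome, since either monoester is carried on to the same diester.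

## Route

Step 1
Reactants: 1 methyl 3,3-dimethylpent-4-enoate
Product: 3 methyl 3,3-dimethyl-4-oxobutanoate, via ozonide 2 (not isolated)
Conditions: O3, CH2Cl2, −78 °C; then Me2S, −78 °C to rt
Reagents that add atoms: ozone, [O-][O+]=O
Why: Ozonolysis with reductive work-up cleaves the only alkene; the aldehyde formed sits on a quaternary carbon and cannot enolise or condense.

Step 2
Reactants: 3 methyl 3,3-dimethyl-4-oxobutanoate
Product: 5 (5R)-4,4-dimethyl-5-(prop-2-en-1-yl)oxolan-2-one, via hydroxy ester 4 (not isolated)
Conditions: (+)-Ipc2B(allyl) (1 M in pentane), Et2O, −78 °C; then NaOH, H2O2, 0 °C to rt; then 1 M HCl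
Reagents that add atoms: (+)-B-allyldiisopinocampheylborane, C=CCB([C@H]1C[C@H]2C[C@@H]([C@@H]1C)C2(C)C)[C@H]1C[C@H]2C[C@@H]([C@@H]1C)C2(C)C
Why: Brown allylboration through a closed chair transition state; the reagent derived from (−)-α-pinene should deliver the allyl group to the re face of the hindered aldehyde and set C7 as R, and the γ-hydroxy ester closes to the lactone under gem-dimethyl assistance, which gives a stable compound on which the enantiomeric purity can be checked.

Step 3
Reactants: 5 (5R)-4,4-dimethyl-5-(prop-2-en-1-yl)oxolan-2-one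
Product: 8 (4R)-4-[(tert-butyldimethylsilyl)oxy]-3,3-dimethylhept-6-enoic acid, via lithium carboxylate 6 (not isolated), via bis-silyl derivative 7 (not isolated)
Conditions: LiOH, THF/H2O, rt; evaporate; TBSCl, imidazole, DMF, 50 °C; then K2CO3, MeOH/THF/H2O, rt; aq. citric acid
Reagents that add atoms: lithium hydroxide, [Li+].[OH-]; tert-butyldimethylsilyl chloride, CC(C)(C)[Si](C)(C)Cl
Why: Saponification, exhaustive silylation of the carboxylate salt and selective cleavage of the labile silyl ester is the standard way to a silyl-protected γ-hydroxy acid; the acid is never set free while the hydroxyl is unprotected, which should prevent re-lactonisation.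

Step 4
Reactants: 9 2,2-dimethoxyacetaldehyde, 10 3-(triphenyl-λ5-phosphanylidene)butan-2-one
Product: 11 (3E)-5,5-dimethoxy-3-methylpent-3-en-2-one
Conditions: CH2Cl2 (9 used as its 60% aqueous solution), 40 °C
Reagents that add atoms: none
Why: Wittig olefination with a stabilised acyl ylide, which tolerates water and should give the E enone with the acyl group trans to the acetal carbon.

Step 5
Reactants: 11 (3E)-5,5-dimethoxy-3-methylpent-3-en-2-one
Product: 12 (2R,3E)-5,5-dimethoxy-3-methylpent-3-en-2-ol
Conditions: (S)-Me-CBS oxazaborolidine [(S)-1-methyl-3,3-diphenyltetrahydro-1H,3H-pyrrolo[1,2-c][1,3,2]oxazaborole] (10 mol%), catecholborane, toluene, −78 °C; then MeOH, aq. NaOH wash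
Reagents that add atoms: none
Why: Corey–Bakshi–Shibata reduction; the branched alkenyl group acts as the large and the methyl as the small substituent, so the (S)-catalyst should give the 2R carbinol, and 1,2-reduction is favoured by catecholborane at low temperature.

Step 6
Reactants: 8 (4R)-4-[(tert-butyldimethylsilyl)oxy]-3,3-dimethylhept-6-enoic acid, 12 (2R,3E)-5,5-dimethoxy-3-methylpent-3-en-2-ol
Product: 13 (2R,3E)-5,5-dimethoxy-3-methylpent-3-en-2-yl (4R)-4-[(tert-butyldimethylsilyl)oxy]-3,3-dimethylhept-6-enoate
Conditions: DCC, DMAP (cat.), CH2Cl2, 0 °C to rt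
Reagents that add atoms: none
Why: Steglich esterification under neutral conditions, which leaves the acetal, the silyl ether and the carbinol configuration untouched.

Step 7
Reactants: 13 (2R,3E)-5,5-dimethoxy-3-methylpent-3-en-2-yl (4R)-4-[(tert-butyldimethylsilyl)oxy]-3,3-dimethylhept-6-enoate
Product: 17 methyl (2S,3R,4E)-3-(dimethoxymethyl)-4-methyl-2-[(3R)-3-[(tert-butyldimethylsilyl)oxy]-2-methylhex-5-en-2-yl]hex-4-enoate, via silyl ketene acetal 14 (not isolated), via trimethylsilyl ester 15 (not isolated), via carboxylic acid 16 (not isolated)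
Conditions: LiN(iPr)2, THF/DMPU (4:1), −78 °C; Me3SiCl, −78 °C to 50 °C; MeOH; then Me3SiCHN2, toluene/MeOH, 0 °C
Reagents that add atoms: (trimethylsilyl)diazomethane, C[Si](C)(C)C=[N+]=[N-]
Why: Ireland–Claisen rearrangement; enolisation in the presence of DMPU should give the Z(O) enolate and hence the Z silyl ketene acetal, and the chair transition state with the carbinol methyl group equatorial and the E alkene passes the 2R configuration on to C11 (R) and C5 (S) in the syn relation that becomes cis on ring A, leaving an E-configured butenyl group; the acid is esterified in the same operation.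

Step 8
Reactants: 17 methyl (2S,3R,4E)-3-(dimethoxymethyl)-4-methyl-2-[(3R)-3-[(tert-butyldimethylsilyl)oxy]-2-methylhex-5-en-2-yl]hex-4-enoate
Product: 18 methyl (5S,7R,11R)-7-[(tert-butyldimethylsilyl)oxy]-11-(dimethoxymethyl)-6,6,10-trimethylcyclohept-9-ene-5-carboxylate
Conditions: second-generation Grubbs catalyst (H2IMes)(PCy3)Cl2Ru=CHPh (5 mol%), toluene (2 mM), 80 °C
Reagents that add atoms: none
Why: Ring-closing metathesis between the terminal alkene and the trisubstituted butenyl group; the gem-dimethyl group favours the seven-membered ring, propene leaves, and no other alkene is present to compete.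

Step 9
Reactants: 18 methyl (5S,7R,11R)-7-[(tert-butyldimethylsilyl)oxy]-11-(dimethoxymethyl)-6,6,10-trimethylcyclohept-9-ene-5-carboxylate
Product: 19 (5S,7R,11R)-7-[(tert-butyldimethylsilyl)oxy]-11-(dimethoxymethyl)-6,6,10-trimethylcyclohept-9-ene-5-carbaldehyde
Conditions: iBu2AlH, CH2Cl2, −78 °C; MeOH, then aq. potassium sodium tartrate
Reagents that add atoms: none
Why: Partial reduction of a hindered α-branched methyl ester; the tetrahedral aluminium hemiacetal should persist at −78 °C and release the aldehyde only on work-up.

Step 10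
Reactants: 19 (5S,7R,11R)-7-[(tert-butyldimethylsilyl)oxy]-11-(dimethoxymethyl)-6,6,10-trimethylcyclohept-9-ene-5-carbaldehyde
Product: 20 tert-butyl{[(5S,7R,11R)-11-(dimethoxymethyl)-5-ethenyl-6,6,10-trimethylcyclohept-9-en-7-yl]oxy}dimethylsilane
Conditions: Ph3PCH3Br, KOtBu, THF, 0 °C; then 19, −78 °C to 0 °C
Reagents that add atoms: methyltriphenylphosphonium bromide, C[P+](c1ccccc1)(c1ccccc1)c1ccccc1.[Br-]
Why: Wittig methylenation; the unstabilised ylide adds faster than it deprotonates the hindered C5 position, so the C5 configuration should be kept.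

Step 11
Reactants: 20 tert-butyl{[(5S,7R,11R)-11-(dimethoxymethyl)-5-ethenyl-6,6,10-trimethylcyclohept-9-en-7-yl]oxy}dimethylsilane
Product: 21 (5S,7R,11R)-7-[(tert-butyldimethylsilyl)oxy]-5-ethenyl-6,6,10-trimethylcyclohept-9-ene-11-carbaldehyde
Conditions: Et3SiOTf, 2,4,6-collidine, CH2Cl2, 0 °C; then H2O
Reagents that add atoms: water, O
Why: Cleavage of a dimethyl acetal through a collidinium intermediate under buffered, non-acidic conditions, which should spare the silyl ether and neither epimerise C11 nor move the ring alkene into conjugation; the aldehyde is used at once.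

Step 12
Reactants: 21 (5S,7R,11R)-7-[(tert-butyldimethylsilyl)oxy]-5-ethenyl-6,6,10-trimethylcyclohept-9-ene-11-carbaldehyde, 22 methyl 2-(bromomethyl)acrylate
Product: 23 methyl 4-{(5S,7R,11R)-7-[(tert-butyldimethylsilyl)oxy]-5-ethenyl-6,6,10-trimethylcyclohept-9-en-11-yl}-4-hydroxy-2-methylidenebutanoate (both C1 epimers)
Conditions: Zn dust, sat. aq. NH4Cl/THF, rt
Reagents that add atoms: none
Why: Barbier-type allylation with the zinc reagent formed in place from the bromomethyl acrylate; the near-neutral aqueous medium suits the epimerisable aldehyde, and the configuration of the new carbinol is irrelevant because it is oxidised next.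

Step 13
Reactants: 23 methyl 4-{(5S,7R,11R)-7-[(tert-butyldimethylsilyl)oxy]-5-ethenyl-6,6,10-trimethylcyclohept-9-en-11-yl}-4-hydroxy-2-methylidenebutanoate
Product: 24 methyl 4-{(5S,7R,11R)-7-[(tert-butyldimethylsilyl)oxy]-5-ethenyl-6,6,10-trimethylcyclohept-9-en-11-yl}-2-methylidene-4-oxobutanoate
Conditions: Dess–Martin periodinane, NaHCO3, CH2Cl2, 0 °C
Reagents that add atoms: none
Why: Dess–Martin oxidation under buffered neutral conditions, chosen so that the acidic C2 methylene between ketone and acrylate is not deprotonated; the ketone is carried on without storage.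

Step 14
Reactants: 24 methyl 4-{(5S,7R,11R)-7-[(tert-butyldimethylsilyl)oxy]-5-ethenyl-6,6,10-trimethylcyclohept-9-en-11-yl}-2-methylidene-4-oxobutanoate
Product: 25 methyl 2-[(2-{(5S,7R,11R)-7-[(tert-butyldimethylsilyl)oxy]-5-ethenyl-6,6,10-trimethylcyclohept-9-en-11-yl}-1,3-dioxolan-2-yl)methyl]prop-2-enoate
Conditions: Me3SiOCH2CH2OSiMe3, Me3SiOTf (10 mol%), CH2Cl2, −78 °C to −30 °C; pyridine quench
Reagents that add atoms: 1,2-bis(trimethylsilyloxy)ethane, C[Si](C)(C)OCCO[Si](C)(C)C
Why: Noyori ketalisation works aprotically at low temperature and is the method of choice for β,γ-unsaturated ketones, so neither migration of the acrylate double bond nor epimerisation at C11 is expected.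

Step 15
Reactants: 25 methyl 2-[(2-{(5S,7R,11R)-7-[(tert-butyldimethylsilyl)oxy]-5-ethenyl-6,6,10-trimethylcyclohept-9-en-11-yl}-1,3-dioxolan-2-yl)methyl]prop-2-enoate
Product: 26 methyl (5S,7R,11R)-7-[(tert-butyldimethylsilyl)oxy]-1,1-(ethylenedioxy)-6,6,10-trimethylbicyclo[5.4.0]undeca-3,9-diene-3-carboxylate (longipinane locants; cis ring fusion)
Conditions: second-generation Hoveyda–Grubbs catalyst (H2IMes)Cl2Ru=CH(C6H4-2-OiPr) (5 mol%), toluene, 80 °C
Reagents that add atoms: none
Why: Ring-closing metathesis of a vinyl group with a 2-substituted acrylate gives the six-membered trisubstituted enoate; the cis arrangement of the two arms makes the closure easy and the trisubstituted ring-A alkene should stay out of it.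

Step 16
Reactants: 26 methyl (5S,7R,11R)-7-[(tert-butyldimethylsilyl)oxy]-1,1-(ethylenedioxy)-6,6,10-trimethylbicyclo[5.4.0]undeca-3,9-diene-3-carboxylate
Product: 27 methyl (5S,7R,9R,10S,11R)-7-[(tert-butyldimethylsilyl)oxy]-9,10-epoxy-1,1-(ethylenedioxy)-6,6,10-trimethylbicyclo[5.4.0]undec-3-ene-3-carboxylate (epoxide on the face of the ring-fusion hydrogens)
Conditions: mCPBA, NaHCO3, CH2Cl2, 0 °C
Reagents that add atoms: 3-chloroperbenzoic acid, OOC(=O)c1cccc(Cl)c1
Why: Prilezhaev epoxidation picks the electron-rich trisubstituted alkene over the enoate; the dioxolane on C1 and the silyloxy group on C7 both shield the concave face, so the oxygen should enter syn to H11 and set C9 as R.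

Step 17
Reactants: 27 methyl (5S,7R,9R,10S,11R)-7-[(tert-butyldimethylsilyl)oxy]-9,10-epoxy-1,1-(ethylenedioxy)-6,6,10-trimethylbicyclo[5.4.0]undec-3-ene-3-carboxylate
Product: 28 methyl (3S,4R,5S,7R,9R,10R,11R)-7-[(tert-butyldimethylsilyl)oxy]-1,1-(ethylenedioxy)-9-hydroxy-3-demethyllongipinane-3-carboxylate
Conditions: Cp2TiCl2 (2.5 equiv), Mn dust, THF, rt (green Cp2TiCl); slow addition of 27; then aq. NaH2PO4
Reagents that add atoms: none
Why: Electron transfer from Cp2TiCl (trivalent titanium) to the epoxide oxygen breaks the C10–O bond homolytically and leaves a titanium alkoxide on C9 and a tertiary radical on C10, the more substituted position. The radical adds to C4, the β-carbon of the unsaturated ester, and a second equivalent of the reductant turns the resulting C3 radical into a titanium ester enolate that is protonated on work-up; this reductive trapping pulls the otherwise reversible closure forward. The closest known reaction type is the titanocene-mediated reductive opening of epoxides with radical cyclisation onto unsaturated carbonyl acceptors, which includes 4-exo closures to cyclobutanes. One ring is closed, the cyclobutane C4–C5–C11–C10, in the 4-exo-trig mode. C9 keeps the configuration set by the epoxidation because its C–O bond is never broken. C10 and C4 are fixed by the cis ring fusion: C4 hangs on the face of ring A opposite to the bulky titanium alkoxide, so the planar radical can bond to it only from that face and the methyl group ends up on the outside of the new ring. C3 is set by protonation of the enolate, expected from the open C5 side, which gives the 3S ester that step 18 corrects. The step needs cyclisation to outrun reduction or hydrogen loss of the tertiary radical and needs attack at C4 and not C3; the bicycle that holds C4 within reach of C10 and the polarity match between a nucleophilic alkyl radical and the ester-bearing alkene provide for both.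

Step 18
Reactants: 28 methyl (3S,4R,5S,7R,9R,10R,11R)-7-[(tert-butyldimethylsilyl)oxy]-1,1-(ethylenedioxy)-9-hydroxy-3-demethyllongipinane-3-carboxylate
Product: 29 methyl (3R,4R,5S,7R,9R,10R,11R)-7-[(tert-butyldimethylsilyl)oxy]-1,1-(ethylenedioxy)-9-hydroxy-3-demethyllongipinane-3-carboxylate
Conditions: NaOMe (0.3 equiv), MeOH, 50 °C
Reagents that add atoms: none
Why: Base-mediated epimerisation through the ester enolate; the 3R ester avoids the contact with the C10 methyl group that the 3S ester suffers, as in the cis and trans pinanes, and should be the thermodynamic product, while lactonisation with the C9 hydroxyl is geometrically impossible.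

Step 19
Reactants: 29 methyl (3R,4R,5S,7R,9R,10R,11R)-7-[(tert-butyldimethylsilyl)oxy]-1,1-(ethylenedioxy)-9-hydroxy-3-demethyllongipinane-3-carboxylate
Product: 30 (3R,4R,5S,7R,9R,10R,11R)-7-[(tert-butyldimethylsilyl)oxy]-1,1-(ethylenedioxy)-3-(hydroxymethyl)-3-demethyllongipinan-9-ol
Conditions: LiAlH4, THF, 0 °C
Reagents that add atoms: none
Why: Hydride reduction of the ester to the primary alcohol; ketal and silyl ether are inert.

Step 20
Reactants: 30 (3R,4R,5S,7R,9R,10R,11R)-7-[(tert-butyldimethylsilyl)oxy]-1,1-(ethylenedioxy)-3-(hydroxymethyl)-3-demethyllongipinan-9-ol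
Product: 31 [(3R,4R,5S,7R,9R,10R,11R)-7-[(tert-butyldimethylsilyl)oxy]-1,1-(ethylenedioxy)-9-hydroxy-3-demethyllongipinan-3-yl]methyl 4-methylbenzenesulfonate
Conditions: TsCl, Et3N, DMAP (cat.), CH2Cl2, 0 °C
Reagents that add atoms: 4-methylbenzenesulfonyl chloride, Cc1ccc(cc1)S(Cl)(=O)=O
Why: Sulfonylation should take the primary alcohol only, since the C9 hydroxyl is secondary and neopentylic.

Step 21
Reactants: 31 [(3R,4R,5S,7R,9R,10R,11R)-7-[(tert-butyldimethylsilyl)oxy]-1,1-(ethylenedioxy)-9-hydroxy-3-demethyllongipinan-3-yl]methyl 4-methylbenzenesulfonate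
Product: 32 (3R,4S,5S,7R,9R,10R,11R)-7-[(tert-butyldimethylsilyl)oxy]-1,1-(ethylenedioxy)longipinan-9-ol
Conditions: LiEt3BH, THF, 0 °C to 50 °C
Reagents that add atoms: none
Why: SN2 displacement of a primary sulfonate by hydride gives the C3 methyl group; the C9 alkoxide formed in passing cannot reach the sulfonate carbon.

Step 22
Reactants: 32 (3R,4S,5S,7R,9R,10R,11R)-7-[(tert-butyldimethylsilyl)oxy]-1,1-(ethylenedioxy)longipinan-9-ol
Product: 33 (3R,4S,5S,7R,9R,10R,11R)-7,9-dihydroxylongipinan-1-one
Conditions: 2 M HCl, THF, 40 °C
Reagents that add atoms: water, O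
Why: Aqueous acid hydrolyses the dioxolane and the silyl ether in one operation; dilute acid at mild temperature should not ionise the C9 carbinol.

Step 23
Reactants: 33 (3R,4S,5S,7R,9R,10R,11R)-7,9-dihydroxylongipinan-1-one, 34 angelic acid [(2Z)-2-methylbut-2-enoic acid]
Product: 37 (3R,4S,5S,7R,9R,10R,11R)-1-oxolongipinane-7,9-diyl bis[(2Z)-2-methylbut-2-enoate] (CNP0283599.1), via mixed anhydride 35 (not isolated), via 9-monoangelate 36 (not isolated)
Conditions: 34 (3 equiv), 2,4,6-trichlorobenzoyl chloride (3 equiv), Et3N, toluene, rt; then 33, toluene, 80 °C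
Reagents that add atoms: angelic acid (second equivalent), C/C=C(/C)C(=O)O
Why: Yamaguchi-type acylation through the mixed anhydride, run thermally and without a nucleophilic catalyst, since reversible nucleophilic addition is the pathway by which angelates drift to tiglates. Each hydroxyl consumes one molecule of the anhydride, so two molecules of 34 are built in, the first giving the monoester and the second the diester, and both hindered secondary alcohols should be acylated with retention of the Z geometry.

## Compound list

1 | methyl 3,3-dimethylpent-4-enoate | COC(=O)CC(C)(C)C=C | starting material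
2 | methyl 3-methyl-3-(1,2,4-trioxolan-3-yl)butanoate (ozonide) | COC(=O)CC(C)(C)C1OCOO1 | intermediate (not isolated)
3 | methyl 3,3-dimethyl-4-oxobutanoate | COC(=O)CC(C)(C)C=O | intermediate
4 | methyl (4R)-4-hydroxy-3,3-dimethylhept-6-enoate | COC(=O)CC(C)(C)[C@H](O)CC=C | intermediate (not isolated)
5 | (5R)-4,4-dimethyl-5-(prop-2-en-1-yl)oxolan-2-one | C=CC[C@H]1OC(=O)CC1(C)C | intermediate
6 | lithium (4R)-4-hydroxy-3,3-dimethylhept-6-enoate | [Li+].[O-]C(=O)CC(C)(C)[C@H](O)CC=C | intermediate (not isolated)
7 | tert-butyldimethylsilyl (4R)-4-[(tert-butyldimethylsilyl)oxy]-3,3-dimethylhept-6-enoate | CC(C)(C)[Si](C)(C)OC(=O)CC(C)(C)[C@H](O[Si](C)(C)C(C)(C)C)CC=C | intermediate (not isolated)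
8 | (4R)-4-[(tert-butyldimethylsilyl)oxy]-3,3-dimethylhept-6-enoic acid | OC(=O)CC(C)(C)[C@H](O[Si](C)(C)C(C)(C)C)CC=C | intermediate
9 | 2,2-dimethoxyacetaldehyde | COC(OC)C=O | starting material
10 | 3-(triphenyl-λ5-phosphanylidene)butan-2-one | CC(=O)C(C)=P(c1ccccc1)(c1ccccc1)c1ccccc1 | starting material
11 | (3E)-5,5-dimethoxy-3-methylpent-3-en-2-one | CC(=O)/C(C)=C/C(OC)OC | intermediate
12 | (2R,3E)-5,5-dimethoxy-3-methylpent-3-en-2-ol | C[C@@H](O)/C(C)=C/C(OC)OC | intermediate
13 | (2R,3E)-5,5-dimethoxy-3-methylpent-3-en-2-yl (4R)-4-[(tert-butyldimethylsilyl)oxy]-3,3-dimethylhept-6-enoate | C=CC[C@@H](O[Si](C)(C)C(C)(C)C)C(C)(C)CC(=O)O[C@H](C)/C(C)=C/C(OC)OC | intermediate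
14 | Z-configured trimethylsilyl ketene acetal of 13 | C=CC[C@@H](O[Si](C)(C)C(C)(C)C)C(C)(C)/C=C(\O[Si](C)(C)C)O[C@H](C)/C(C)=C/C(OC)OC | intermediate (not isolated)
15 | trimethylsilyl (2S,3R,4E)-3-(dimethoxymethyl)-4-methyl-2-[(3R)-3-[(tert-butyldimethylsilyl)oxy]-2-methylhex-5-en-2-yl]hex-4-enoate | C=CC[C@@H](O[Si](C)(C)C(C)(C)C)C(C)(C)[C@@H](C(=O)O[Si](C)(C)C)[C@@H](C(OC)OC)/C(C)=C/C | intermediate (not isolated)
16 | (2S,3R,4E)-3-(dimethoxymethyl)-4-methyl-2-[(3R)-3-[(tert-butyldimethylsilyl)oxy]-2-methylhex-5-en-2-yl]hex-4-enoic acid | C=CC[C@@H](O[Si](C)(C)C(C)(C)C)C(C)(C)[C@@H](C(=O)O)[C@@H](C(OC)OC)/C(C)=C/C | intermediate (not isolated)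
17 | methyl (2S,3R,4E)-3-(dimethoxymethyl)-4-methyl-2-[(3R)-3-[(tert-butyldimethylsilyl)oxy]-2-methylhex-5-en-2-yl]hex-4-enoate | C=CC[C@@H](O[Si](C)(C)C(C)(C)C)C(C)(C)[C@@H](C(=O)OC)[C@@H](C(OC)OC)/C(C)=C/C | intermediate
18 | methyl (5S,7R,11R)-7-[(tert-butyldimethylsilyl)oxy]-11-(dimethoxymethyl)-6,6,10-trimethylcyclohept-9-ene-5-carboxylate | COC(=O)[C@H]1[C@@H](C(OC)OC)C(C)=CC[C@@H](O[Si](C)(C)C(C)(C)C)C1(C)C | intermediate
19 | (5S,7R,11R)-7-[(tert-butyldimethylsilyl)oxy]-11-(dimethoxymethyl)-6,6,10-trimethylcyclohept-9-ene-5-carbaldehyde | O=C[C@H]1[C@@H](C(OC)OC)C(C)=CC[C@@H](O[Si](C)(C)C(C)(C)C)C1(C)C | intermediate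
20 | tert-butyl{[(5S,7R,11R)-11-(dimethoxymethyl)-5-ethenyl-6,6,10-trimethylcyclohept-9-en-7-yl]oxy}dimethylsilane | C=C[C@H]1[C@@H](C(OC)OC)C(C)=CC[C@@H](O[Si](C)(C)C(C)(C)C)C1(C)C | intermediate
21 | (5S,7R,11R)-7-[(tert-butyldimethylsilyl)oxy]-5-ethenyl-6,6,10-trimethylcyclohept-9-ene-11-carbaldehyde | C=C[C@H]1[C@@H](C=O)C(C)=CC[C@@H](O[Si](C)(C)C(C)(C)C)C1(C)C | intermediate
22 | methyl 2-(bromomethyl)acrylate | C=C(CBr)C(=O)OC | starting material
23 | methyl 4-{(5S,7R,11R)-7-[(tert-butyldimethylsilyl)oxy]-5-ethenyl-6,6,10-trimethylcyclohept-9-en-11-yl}-4-hydroxy-2-methylidenebutanoate (both C1 epimers) | C=C[C@H]1[C@@H](C(O)CC(=C)C(=O)OC)C(C)=CC[C@@H](O[Si](C)(C)C(C)(C)C)C1(C)C | intermediate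
24 | methyl 4-{(5S,7R,11R)-7-[(tert-butyldimethylsilyl)oxy]-5-ethenyl-6,6,10-trimethylcyclohept-9-en-11-yl}-2-methylidene-4-oxobutanoate | C=C[C@H]1[C@@H](C(=O)CC(=C)C(=O)OC)C(C)=CC[C@@H](O[Si](C)(C)C(C)(C)C)C1(C)C | intermediate
25 | methyl 2-[(2-{(5S,7R,11R)-7-[(tert-butyldimethylsilyl)oxy]-5-ethenyl-6,6,10-trimethylcyclohept-9-en-11-yl}-1,3-dioxolan-2-yl)methyl]prop-2-enoate | C=C[C@H]1[C@@H](C2(CC(=C)C(=O)OC)OCCO2)C(C)=CC[C@@H](O[Si](C)(C)C(C)(C)C)C1(C)C | intermediate
26 | methyl (5S,7R,11R)-7-[(tert-butyldimethylsilyl)oxy]-1,1-(ethylenedioxy)-6,6,10-trimethylbicyclo[5.4.0]undeca-3,9-diene-3-carboxylate (longipinane locants, cis-fused) | CC(C)(C)[Si](C)(C)O[C@@H]1CC=C(C)[C@@H]2C3(OCCO3)CC(C(=O)OC)=C[C@@H]2C1(C)C | intermediate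
27 | methyl (5S,7R,9R,10S,11R)-7-[(tert-butyldimethylsilyl)oxy]-9,10-epoxy-1,1-(ethylenedioxy)-6,6,10-trimethylbicyclo[5.4.0]undec-3-ene-3-carboxylate | CC(C)(C)[Si](C)(C)O[C@@H]1C[C@H]2O[C@@]2(C)[C@@H]3C4(OCCO4)CC(C(=O)OC)=C[C@@H]3C1(C)C | intermediate
28 | methyl (3S,4R,5S,7R,9R,10R,11R)-7-[(tert-butyldimethylsilyl)oxy]-1,1-(ethylenedioxy)-9-hydroxy-3-demethyllongipinane-3-carboxylate | CC(C)(C)[Si](C)(C)O[C@@H]1C[C@@H](O)[C@]2(C)[C@@H]3[C@@H]([C@H]2C4(OCCO4)C[C@@H]3C(=O)OC)C1(C)C | intermediate
29 | methyl (3R,4R,5S,7R,9R,10R,11R)-7-[(tert-butyldimethylsilyl)oxy]-1,1-(ethylenedioxy)-9-hydroxy-3-demethyllongipinane-3-carboxylate | CC(C)(C)[Si](C)(C)O[C@@H]1C[C@@H](O)[C@]2(C)[C@@H]3[C@@H]([C@H]2C4(OCCO4)C[C@H]3C(=O)OC)C1(C)C | intermediate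
30 | (3R,4R,5S,7R,9R,10R,11R)-7-[(tert-butyldimethylsilyl)oxy]-1,1-(ethylenedioxy)-3-(hydroxymethyl)-3-demethyllongipinan-9-ol | CC(C)(C)[Si](C)(C)O[C@@H]1C[C@@H](O)[C@]2(C)[C@@H]3[C@@H]([C@H]2C4(OCCO4)C[C@H]3CO)C1(C)C | intermediate
31 | [(3R,4R,5S,7R,9R,10R,11R)-7-[(tert-butyldimethylsilyl)oxy]-1,1-(ethylenedioxy)-9-hydroxy-3-demethyllongipinan-3-yl]methyl 4-methylbenzenesulfonate | CC(C)(C)[Si](C)(C)O[C@@H]1C[C@@H](O)[C@]2(C)[C@@H]3[C@@H]([C@H]2C4(OCCO4)C[C@H]3COS(=O)(=O)c5ccc(C)cc5)C1(C)C | intermediate
32 | (3R,4S,5S,7R,9R,10R,11R)-7-[(tert-butyldimethylsilyl)oxy]-1,1-(ethylenedioxy)longipinan-9-ol | CC(C)(C)[Si](C)(C)O[C@@H]1C[C@@H](O)[C@]2(C)[C@@H]3[C@@H]([C@H]2C4(OCCO4)C[C@H]3C)C1(C)C | intermediate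
33 | (3R,4S,5S,7R,9R,10R,11R)-7,9-dihydroxylongipinan-1-one | O[C@@H]1C[C@@H](O)[C@]2(C)[C@@H]3[C@@H]([C@H]2C(=O)C[C@H]3C)C1(C)C | intermediate
34 | angelic acid | C/C=C(/C)C(=O)O | starting material
35 | (2Z)-2-methylbut-2-enoic 2,4,6-trichlorobenzoic anhydride | C/C=C(/C)C(=O)OC(=O)c1c(Cl)cc(Cl)cc1Cl | intermediate (not isolated)
36 | (3R,4S,5S,7R,9R,10R,11R)-7-hydroxy-1-oxolongipinan-9-yl (2Z)-2-methylbut-2-enoate | O[C@@H]1C[C@@H](OC(=O)/C(C)=C\C)[C@]2(C)[C@@H]3[C@@H]([C@H]2C(=O)C[C@H]3C)C1(C)C | intermediate (not isolated)
37 | (3R,4S,5S,7R,9R,10R,11R)-1-oxolongipinane-7,9-diyl bis[(2Z)-2-methylbut-2-enoate] (CNP0283599.1) | C/C=C(/C)C(=O)O[C@@H]1C[C@@H](OC(=O)/C(C)=C\C)[C@]2(C)[C@@H]3[C@@H]([C@H]2C(=O)C[C@H]3C)C1(C)C | target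

## Step count and least certain steps

Total: 23 steps. Longest linear sequence: 21 steps (steps 1–3 and 6–23); steps 4 and 5 make the second fragment.

**Step 17 (key step).** The most likely failure is loss of the tertiary C10 radical before it cyclises. The 4-exo closure is reversible and needs a twisted conformer of ring A, so capture of the radical by a second titanium centre, followed by β-hydrogen loss to an allylic alcohol or by simple reduction, can win. The fallback sets out from 27. MgBr2·OEt2 opens the epoxide to the tertiary bromide with the C9 hydroxyl in place, bromohydrin F1. Slow addition of Bu3SnH with AIBN in benzene at 80 °C then generates the same C10 radical in a metal-free chain, in which no titanium is present to cause elimination and the cyclised ester radical is quenched by hydrogen transfer. This returns to the route at 28 (as a C3 mixture that step 18 equilibrates).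

**Step 7.** What may go wrong is incomplete control of the ketene acetal geometry, which would erode the configuration at C5 while C11 stays secured by the chair and the carbinol centre; slow rearrangement between two hindered carbons is the second concern. The fallback sets out from 18 contaminated with its C5 epimer F2. Bu4NF removes the silyl group to give the hydroxy esters F3. DBU in toluene at 100 °C equilibrates C5 through the ester enolate, and only the epimer with C4 and the C7 oxygen on the same face can close, so the mixture drains into the bridged lactone F4. iBu2AlH gives lactol F5, Ph3P=CH2 gives the vinyl alcohol F6, and tBuMe2SiOTf with 2,6-lutidine returns to the route at 20.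

**Step 8.** The risk is slow engagement of the trisubstituted, allylically branched alkene by the ruthenium carbene, leading to dimerisation through the terminal alkene. The fallback sets out from 17: ozonolysis (O3, then Me2S) cleaves both alkenes to the keto aldehyde F7, and an intramolecular McMurry coupling (TiCl3(DME)1.5 with Zn–Cu couple, DME, reflux, high dilution) joins C9 and C10 directly, returning at 18. It has its own weak point, loss of methanol from the β-methoxy ketone, and is held in reserve only.

**Step 14 (with step 13).** The process to fear is migration of the acrylate double bond into conjugation with the C1 ketone, or epimerisation at C11, while the free ketone 24 exists. The fallback sets out from 23 and reverses the order. Metathesis on the free alcohol gives the bicyclic hydroxy ester F8, and Dess–Martin oxidation gives the cyclic keto ester F9. Ketalisation of F9 returns at 26; in the ring the ketal with the double bond at C3=C4 is the thermodynamic form, so a migrated double bond is pulled back during ketalisation.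

**Step 23.** The risks are incomplete acylation of the two neopentylic alcohols, with the sequence stalling at the monoester stage, and Z-to-E isomerisation during forcing. The fallback sets out from 32 and builds the angelate double bonds after the ester bonds. Bu4NF gives the ketal diol F10. DCC and DMAP with 2-[bis(2,2,2-trifluoroethoxy)phosphoryl]propanoic acid, an acid that cannot isomerise, give the bis(phosphonate) F11. A double Still–Gennari olefination (KN(SiMe3)2, 18-crown-6, acetaldehyde, −78 °C) gives the Z,Z ketal diester F12, and PPTS in wet acetone releases the ketone, returning at 37.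

## Further compounds

F1 | step 17 | methyl (5S,7R,9R,10R,11S)-10-bromo-7-[(tert-butyldimethylsilyl)oxy]-1,1-(ethylenedioxy)-9-hydroxy-6,6,10-trimethylbicyclo[5.4.0]undec-3-ene-3-carboxylate (bromide trans to the C9 hydroxyl) | CC(C)(C)[Si](C)(C)O[C@@H]1C[C@@H](O)[C@@](Br)(C)[C@@H]2C3(OCCO3)CC(C(=O)OC)=C[C@@H]2C1(C)C
F2 | step 7 | C5 epimer of 18 | COC(=O)[C@@H]1[C@@H](C(OC)OC)C(C)=CC[C@@H](O[Si](C)(C)C(C)(C)C)C1(C)C
F3 | step 7 | methyl (7R,11R)-11-(dimethoxymethyl)-7-hydroxy-6,6,10-trimethylcyclohept-9-ene-5-carboxylate (both C5 epimers) | COC(=O)C1[C@@H](C(OC)OC)C(C)=CC[C@@H](O)C1(C)C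
F4 | step 7 | bridged lactone between the C4 carboxyl and the C7 oxygen of ring A | O=C1O[C@@H]2CC=C(C)[C@H](C(OC)OC)[C@H]1C2(C)C
F5 | step 7 | lactol from F4 (both anomers) | OC1O[C@@H]2CC=C(C)[C@H](C(OC)OC)[C@H]1C2(C)C
F6 | step 7 | (5S,7R,11R)-11-(dimethoxymethyl)-5-ethenyl-6,6,10-trimethylcyclohept-9-en-7-ol | C=C[C@H]1[C@@H](C(OC)OC)C(C)=CC[C@@H](O)C1(C)C
F7 | step 8 | methyl (2S,3S)-2-[(3R)-3-[(tert-butyldimethylsilyl)oxy]-2-methyl-5-oxopentan-2-yl]-3-(dimethoxymethyl)-4-oxopentanoate | O=CC[C@@H](O[Si](C)(C)C(C)(C)C)C(C)(C)[C@@H](C(=O)OC)[C@@H](C(OC)OC)C(C)=O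
F8 | step 14 | methyl (5S,7R,11R)-7-[(tert-butyldimethylsilyl)oxy]-1-hydroxy-6,6,10-trimethylbicyclo[5.4.0]undeca-3,9-diene-3-carboxylate (both C1 epimers) | CC(C)(C)[Si](C)(C)O[C@@H]1CC=C(C)[C@@H]2C(O)CC(C(=O)OC)=C[C@@H]2C1(C)C
F9 | step 14 | methyl (5S,7R,11R)-7-[(tert-butyldimethylsilyl)oxy]-6,6,10-trimethyl-1-oxobicyclo[5.4.0]undeca-3,9-diene-3-carboxylate | CC(C)(C)[Si](C)(C)O[C@@H]1CC=C(C)[C@@H]2C(=O)CC(C(=O)OC)=C[C@@H]2C1(C)C
F10 | step 23 | (3R,4S,5S,7R,9R,10R,11R)-1,1-(ethylenedioxy)longipinane-7,9-diol | O[C@@H]1C[C@@H](O)[C@]2(C)[C@@H]3[C@@H]([C@H]2C4(OCCO4)C[C@H]3C)C1(C)C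
F11 | step 23 | 7,9-bis{2-[bis(2,2,2-trifluoroethoxy)phosphoryl]propanoate} of F10 | CC(C(=O)O[C@@H]1C[C@@H](OC(=O)C(C)P(=O)(OCC(F)(F)F)OCC(F)(F)F)[C@]2(C)[C@@H]3[C@@H]([C@H]2C4(OCCO4)C[C@H]3C)C1(C)C)P(=O)(OCC(F)(F)F)OCC(F)(F)F
F12 | step 23 | 7,9-bis[(2Z)-2-methylbut-2-enoate] of F10 | C/C=C(/C)C(=O)O[C@@H]1C[C@@H](OC(=O)/C(C)=C\C)[C@]2(C)[C@@H]3[C@@H]([C@H]2C4(OCCO4)C[C@H]3C)C1(C)C
A1 | alternative 1 | (2E,6E)-farnesyl diphosphate | CC(C)=CCC/C(C)=C/CC/C(C)=C/COP(=O)(O)OP(=O)(O)O
A2 | alternative 1 | α-longipinene of the target enantiomeric series | C1CC[C@]2(C)[C@@H]3[C@@H]([C@H]2CC=C3C)C1(C)C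
A3 | alternative 2 | 3-{[(tert-butyldiphenylsilyl)oxy]methyl}-3-methylcyclobutan-1-one | CC1(CO[Si](c2ccccc2)(c2ccccc2)C(C)(C)C)CC(=O)C1
A4 | alternative 2 | (E)-but-2-enal (crotonaldehyde) | C/C=C/C=O
A5 | alternative 2 | 2-hydroxy-4-methylbicyclo[3.1.1]heptan-6-one carrying the silyloxymethyl and methyl groups on C7 | CC(C)(C)[Si](c1ccccc1)(c1ccccc1)OC[C@]2(C)[C@@H]3C(=O)[C@H]2[C@@H](O)C[C@H]3C
A6 | alternative 3 | lower homologue with a six-membered ring C, C9 ketone and C1 ketal | C1C(=O)[C@]2(C)[C@@H]3[C@@H]([C@H]2C4(OCCO4)C[C@H]3C)C1(C)C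
A7 | alternative 3 | longipinan-9-one with the C1 ketal | C1CC(=O)[C@]2(C)[C@@H]3[C@@H]([C@H]2C4(OCCO4)C[C@H]3C)C1(C)C
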